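## Retrosynthetic overview
1. Last bond: the enone Cα=Cβ is made by Claisen–Schmidt condensation, which leads back to a 3-alkylated resacetophenone and 4-hydroxybenzaldehyde.
2. Key bond: aryl C-3'–C-1''. Both carbons are innate nucleophiles: the enol α-carbon between the two phenol oxygens, and the terminal vinyl carbon of linalool. The arene carbon is reversed into an electrophile as its phenyl-λ3-iodane phenolate (an enolonium equivalent). The vinyl terminus is carried as a B-alkyl-9-BBN.
3. Stereocentre: it is bought, not made. (R)-(−)-Linalool supplies all ten side-chain carbons and the (R)-carbinol, and no bond to that carbon is ever broken.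
4. Rings: none is formed, both benzene rings are purchased, and no protecting groups are used.

Assumption: commercial (R)-(−)-linalool (ho-wood grade, about 97% ee or better, checked by chiral GC) is the only source of chirality, so the ee of the target equals that of the linalool. Hydroboration and coupling in one flask count as one step.

## Route

**Step 1**
Reactants: 1 2',4'-dihydroxyacetophenone (resacetophenone)
Product: 2 4-acetyl-3-hydroxy-2-(phenyliodonio)phenolate (inner salt; iodine on the ring carbon between the two oxygens)
Conditions: PhI(OAc)2 (1.05 equiv), MeOH, 0 °C, 2 h, dark; filter the precipitate, store cold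
Reagents that add atoms: (diacetoxyiodo)benzene, CC(=O)OI(OC(C)=O)c1ccccc1
Why: Electrophilic aromatic substitution by I(III) (iodonium zwitterion formation, a known compound class for 4-acylresorcinols), in which the doubly activated C-3 attacks the iodane and loss of two AcOH gives the charge-compensated aryl(phenyl)iodonium phenolate, turning the natively nucleophilic enol α-carbon into an enolonium-type electrophile; no stereocentre is involved.

**Step 2**
Reactants: 2 4-acetyl-3-hydroxy-2-(phenyliodonio)phenolate; 3 (R)-(−)-linalool
Product: 5 1-{2,4-dihydroxy-3-[(3R)-3-hydroxy-3,7-dimethyloct-6-en-1-yl]phenyl}ethan-1-one, via bis-9-BBN adduct 4 (not isolated)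
Conditions: 3 (2.2 equiv), 9-BBN-H (0.5 M in THF, 4.6 equiv), 0 °C → rt, 8 h; degassed H2O, Cs2CO3 (4 equiv), 15 min; then 2 (1.0 equiv), PdCl2(dppf)·CH2Cl2 (5 mol %), AsPh3 (5 mol %), DMF/THF/H2O, rt, dark, 12 h; pH 6 buffer work-up (no H2O2)
Reagents that add atoms: none
Why: Proposed new method: Brown hydroboration with 9-BBN takes only the monosubstituted vinyl group (anti-Markovnikov; the trisubstituted alkene is at least 100 times slower; the second equivalent caps the OH) and touches no bond at the carbinol carbon, so the (R)-centre of linalool is carried over unchanged; in the following B-alkyl Suzuki–Miyaura coupling Pd(0) inserts into the ylidic C-3–I(III) bond of 2 at rt with loss of the hypernucleofuge PhI, the hydroxoborate of 4 transmetalates, and dppf-promoted reductive elimination outruns β-hydride elimination, which joins two natively nucleophilic carbons through the enolonium-type iodane without phenol protection; if phenyl were transferred instead, the co-product would be the 3-iodoarene, itself a competent partner, hence the excess of borane; closest known reactions: Pd-catalysed Suzuki couplings of phenyliodonium zwitterions of 4-hydroxycoumarin and 2-hydroxynaphthoquinone with boronic acids, and rt B-alkyl Suzuki couplings of 9-BBN adducts.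

**Step 3**
Reactants: 5 1-{2,4-dihydroxy-3-[(3R)-3-hydroxy-3,7-dimethyloct-6-en-1-yl]phenyl}ethan-1-one; 6 4-hydroxybenzaldehyde
Product: 8 (2E)-1-{2,4-dihydroxy-3-[(3R)-3-hydroxy-3,7-dimethyloct-6-en-1-yl]phenyl}-3-(4-hydroxyphenyl)prop-2-en-1-one (target), via aldol adduct 7 (not isolated)
Conditions: 6 (1.3 equiv), 50% aq KOH (20 equiv), EtOH, rt → 40 °C, 48 h, Ar; ice, 1 M HCl to pH 5–6
Reagents that add atoms: none
Why: Claisen–Schmidt aldol condensation as used for unprotected isoliquiritigenin-type chalcones, in which E1cB dehydration under thermodynamic control gives only the (E)-enone and the H-bonded 2'-hydroxychalcone is preferred over the flavanone for a resorcinol A ring; the saturated tertiary carbinol is inert to base and sees only cold, weakly acidic work-up, so the (R)-centre is not scrambled.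

## Compound list
1 | 2',4'-dihydroxyacetophenone | CC(=O)c1ccc(O)cc1O | starting material
2 | 4-acetyl-3-hydroxy-2-(phenyliodonio)phenolate | CC(=O)c1ccc([O-])c([I+]c2ccccc2)c1O | intermediate
3 | (R)-(−)-linalool, (3R)-3,7-dimethylocta-1,6-dien-3-ol | CC(C)=CCC[C@@](C)(O)C=C | starting material
4 | 9-[(3S)-3-(9-borabicyclo[3.3.1]nonan-9-yloxy)-3,7-dimethyloct-6-en-1-yl]-9-borabicyclo[3.3.1]nonane (same spatial arrangement as 3; the descriptor reads S only because B ranks below C) | CC(C)=CCC[C@@](C)(OB1C2CCCC1CCC2)CCB1C2CCCC1CCC2 | intermediate (not isolated)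
5 | 1-{2,4-dihydroxy-3-[(3R)-3-hydroxy-3,7-dimethyloct-6-en-1-yl]phenyl}ethan-1-one | CC(C)=CCC[C@@](C)(O)CCc1c(O)ccc(C(C)=O)c1O | intermediate
6 | 4-hydroxybenzaldehyde | O=Cc1ccc(O)cc1 | starting material
7 | 1-{2,4-dihydroxy-3-[(3R)-3-hydroxy-3,7-dimethyloct-6-en-1-yl]phenyl}-3-hydroxy-3-(4-hydroxyphenyl)propan-1-one (both epimers at the new carbinol) | CC(C)=CCC[C@@](C)(O)CCc1c(O)ccc(C(=O)CC(O)c2ccc(O)cc2)c1O | intermediate (not isolated)
8 | (2E)-1-{2,4-dihydroxy-3-[(3R)-3-hydroxy-3,7-dimethyloct-6-en-1-yl]phenyl}-3-(4-hydroxyphenyl)prop-2-en-1-one | CC(C)=CCC[C@@](C)(O)CCc1c(O)ccc(C(=O)/C=C/c2ccc(O)cc2)c1O | target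

## Totals, risks and fallbacks
Total step count: 3.
Longest linear sequence: 3 (1 → 2 → 5 → 8). Compound 3 enters at step 2 and compound 6 at step 3.

**Highest risk: step 2.**
- Possible failures:
  - Phenyl rather than oxidoaryl transfer from iodine.
  - An I→O phenyl shift of 2 in base.
  - β-Hydride elimination at the di-ortho-substituted aryl–Pd centre.
  - Consumption of the borane by the released PhI.
- The fallback sets out from 2 and 3 and comes back at 5. It keeps the reversed-polarity arene but avoids the sp3 organometallic.
- A room-temperature Mizoroki–Heck reaction of 2 with free linalool is run with Pd(OAc)2 (5 mol %) and NaHCO3 in DMF in the dark.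
  - Iodonium species are Heck-active at rt.
  - The tertiary allylic alcohol has no carbinol H, so it cannot isomerise to a ketone.
  - The product is 1-{2,4-dihydroxy-3-[(1E,3R)-3-hydroxy-3,7-dimethylocta-1,6-dien-1-yl]phenyl}ethan-1-one F1. It is kept cold and neutral to avoid closure to the 2H-chromene.
- Diimide is then generated at rt from 2-nitrobenzenesulfonyl hydrazide and Et3N. It saturates the 1,2-disubstituted styrenyl alkene about ten times faster than the trisubstituted one, giving 5.

**Second: step 3.**
- Possible failure: the polyphenoxides of 5 and 6 are a poor enolate precursor and a poor electrophile, so conversion may stay low.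
- The fallback sets out from 5 and comes back at 8. It uses base- and Pd-removable capping groups instead of acid-labile ones, because acid could close the chroman at the tertiary alcohol.
- Allyl bromide (1.05 equiv) with K2CO3 in acetone alkylates only the 4-OH, which is not H-bonded. This gives 1-{2-hydroxy-3-[(3R)-3-hydroxy-3,7-dimethyloct-6-en-1-yl]-4-(prop-2-en-1-yloxy)phenyl}ethan-1-one F2.
- Condensation with purchased 4-(prop-2-en-1-yloxy)benzaldehyde F3 (KOH, EtOH, rt) gives (2E)-1-{2-hydroxy-3-[(3R)-3-hydroxy-3,7-dimethyloct-6-en-1-yl]-4-(prop-2-en-1-yloxy)phenyl}-3-[4-(prop-2-en-1-yloxy)phenyl]prop-2-en-1-one F4.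
- Pd(PPh3)4 (5 mol %) with K2CO3 in MeOH removes both allyl groups to give 8.

**Third: step 1.**
- Possible failures: quinoid over-oxidation by the iodane, or attack at C-5.
- The fallback sets out from 1 and comes back at 5. It replaces the I(III) electrophile with an ordinary carbon–iodine(I) bond.
- I2/HIO3 in aqueous EtOH iodinates between the two hydroxyls to give 1-(2,4-dihydroxy-3-iodophenyl)ethan-1-one F5.
- F5 is coupled as its dipotassium salt with the borane 4, made as in step 2. The conditions are SPhos Pd G3 (5 mol %) and aq K3PO4 in THF at 60 °C, and the product is 5.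

## Further compounds
F1 | step 2 | 1-{2,4-dihydroxy-3-[(1E,3R)-3-hydroxy-3,7-dimethylocta-1,6-dien-1-yl]phenyl}ethan-1-one | CC(C)=CCC[C@@](C)(O)/C=C/c1c(O)ccc(C(C)=O)c1O
F2 | step 3 | 1-{2-hydroxy-3-[(3R)-3-hydroxy-3,7-dimethyloct-6-en-1-yl]-4-(prop-2-en-1-yloxy)phenyl}ethan-1-one | CC(C)=CCC[C@@](C)(O)CCc1c(OCC=C)ccc(C(C)=O)c1O
F3 | step 3 | 4-(prop-2-en-1-yloxy)benzaldehyde (purchased) | C=CCOc1ccc(C=O)cc1
F4 | step 3 | (2E)-1-{2-hydroxy-3-[(3R)-3-hydroxy-3,7-dimethyloct-6-en-1-yl]-4-(prop-2-en-1-yloxy)phenyl}-3-[4-(prop-2-en-1-yloxy)phenyl]prop-2-en-1-one | CC(C)=CCC[C@@](C)(O)CCc1c(OCC=C)ccc(C(=O)/C=C/c2ccc(OCC=C)cc2)c1O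
F5 | step 1 | 1-(2,4-dihydroxy-3-iodophenyl)ethan-1-one | CC(=O)c1ccc(O)c(I)c1O
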